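**Retrosynthetic overview**
1. Target 33 ← BBr3 cleavage of octamethyl ether 32 ← Pd(OAc)2/SPhos 5-exo-dig carbopalladation–Suzuki cascade of chloro-alkyne 20 with dihydrobenzofuran boronate 31; this closes the indane five-membered ring and fixes the (Z)-benzylidene.
2. Alkyne 20 ← stereoretentive alkynylation (C2–B becomes C2–C3) of boronic ester 12.
3. 12 ← three-component conjunctive cross-coupling. The strategy rests on indane C1 and C2: adjacent, trans benzylic methines, each carrying one aryl group outside the ring (4-hydroxyphenyl on C1, 3,5-dihydroxyphenyl on C2). Both C–aryl bonds are made across the C1=C2 double bond of the ring A (Z)-styrenyl boronate 7, one from aryllithium 10 (by way of boron, to C2) and one from triflate 9 (by way of palladium, to C1).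
4. 31 ← borylation ← C2 epimerisation ← rhodium-carbene C–H insertion of hydrazone 27 (dihydrofuran ring, C3 set by the catalyst).
5. Ring order: the benzene rings are bought; the dihydrofuran ring of the fragment is formed in step 12; the indane five-membered ring is formed last, in step 15.

Key step: step 5

Assumption 1: the sense of induction of (Sp,Sp)-MandyPhos (step 5) and of Rh2(S-PTAD)4 (step 12) on these substrates is taken as drawn; both are sold in both enantiomeric forms, and the antipode would be used if a first run showed the opposite sense.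
Assumption 2: salts of a product that are only protonated in the quench (alkoxides, acetylides, aryl borates) are treated as the product itself.
Notation: "mac diol" is cis-1,2-dimethyl-1,2-dihydroacenaphthylene-1,2-diol (5); "mac ester" is its cyclic boronic ester. Indane numbering: C1 bears the 4-oxygenated phenyl group, C2 the 3,5-dioxygenated phenyl group, C3 the exocyclic alkene.

**Route**

Step 1
Reactants: 1 1-chloro-3,5-dimethoxybenzene
Product: 2 2-chloro-4,6-dimethoxybenzaldehyde
Conditions: POCl3, DMF, 0 → 90 °C; aq. NaOAc
Reagents that add atoms: N,N-dimethylformamide CN(C)C=O; water O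
Why: Vilsmeier–Haack formylation, in which the chloroiminium ion should attack the position para to one methoxy group and ortho to the other (next to chlorine) in preference to the site between the two methoxy groups, any 4-chloro-2,6-dimethoxy isomer being removed by crystallisation.

Step 2
Reactants: 2 2-chloro-4,6-dimethoxybenzaldehyde
Product: 3 1-chloro-2-ethynyl-3,5-dimethoxybenzene
Conditions: dimethyl (1-diazo-2-oxopropyl)phosphonate, K2CO3, MeOH, rt
Reagents that add atoms: dimethyl (1-diazo-2-oxopropyl)phosphonate COP(=O)(OC)C(=[N+]=[N-])C(C)=O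
Why: Ohira–Bestmann (Seyferth–Gilbert) homologation, in which the diazomethylphosphonate anion adds to the aldehyde and the alkylidene carbene left after loss of phosphate and nitrogen rearranges to the terminal alkyne under conditions that leave the aryl chloride alone.

Step 3
Reactants: 4 acenaphthoquinone
Product: 5 cis-1,2-dimethyl-1,2-dihydroacenaphthylene-1,2-diol (mac diol)
Conditions: MeMgBr (2.5 equiv), THF, 0 °C → rt; aq. NH4Cl; recrystallisation
Reagents that add atoms: methylmagnesium bromide C[Mg]Br
Why: Double Grignard addition to the 1,2-diketone, in which the second methyl group should enter anti to the solvated magnesium alkoxide to give mainly the cis (meso) diol, which is purified by crystallisation and is the only isomer able to form a five-membered cyclic boronate.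

Step 4
Reactants: 3 1-chloro-2-ethynyl-3,5-dimethoxybenzene; 5 mac diol
Product: 7 (Z)-2-(2-chloro-4,6-dimethoxyphenyl)ethenylboronic acid mac ester, via catechol boronate 6 (not isolated)
Conditions: catecholborane, [Rh(cod)Cl]2 (cat.), P(i-Pr)3, Et3N, cyclohexane, rt; then 5, rt
Reagents that add atoms: catecholborane B1Oc2ccccc2O1
Why: Rhodium-catalysed trans-hydroboration of a terminal alkyne through a rhodium vinylidene puts boron and the aryl group cis on the new alkene, and transesterification of the labile catechol ester with the tertiary cis-diol 5 gives the mac ester, chosen over the pinacol ester because it is the boron ligand that lets a β-substituted alkenyl boronate take the conjunctive pathway in step 5.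

Step 5
Reactants: 7 (Z)-2-(2-chloro-4,6-dimethoxyphenyl)ethenylboronic acid mac ester; 8 1-bromo-3,5-dimethoxybenzene; 9 4-methoxyphenyl trifluoromethanesulfonate
Product: 12 (1R,2R)-2-(2-chloro-4,6-dimethoxyphenyl)-1-(3,5-dimethoxyphenyl)-2-(4-methoxyphenyl)ethylboronic acid mac ester, via 3,5-dimethoxyphenyllithium 10 (not isolated), via lithium boronate complex 11 (not isolated)
Conditions: 8, t-BuLi (2 equiv), Et2O, −78 °C; 7, −78 °C → rt; solvent exchange; Pd(OAc)2 (cat.), (Sp,Sp)-MandyPhos [1,1'-bis{bis(4-methoxy-3,5-dimethylphenyl)phosphino}-2,2'-bis{(R)-α-(dimethylamino)benzyl}ferrocene], 9, KOTf, THF, 60 °C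
Reagents that add atoms: none
Why: Conjunctive cross-coupling (palladium-induced 1,2-metallate shift): aryllithium 10 adds to boron of 7 to give the four-coordinate complex 11, oxidative addition of triflate 9 to zerovalent palladium gives a cationic aryl–palladium–bisphosphine species that binds the alkene, the 3,5-dimethoxyphenyl group shifts from boron to the boron-bearing carbon anti to palladium while palladium bonds to the ring A benzylic carbon, and reductive elimination forms the C1–anisyl bond with retention. The closest known reaction type is the Pd(OAc)2/MandyPhos enantioselective conjunctive coupling of β-substituted alkenyl mac boronate complexes with aryl triflates; the present alkene differs in carrying a 2,6-disubstituted aryl group, which is the main uncertainty of the route. No ring is closed. The two new stereocentres (future indane C1 and C2) take their relative configuration from the anti addition of the two aryl groups across the geometrically pure (Z)-alkene, which becomes the trans relationship once C2–B is replaced by C2–C3 with retention, and their absolute configuration from the alkene face selected by the chiral bisphosphine on palladium. The step needs the conjunctive pathway to win over direct Suzuki–Miyaura transmetalation, which the hindered mac diol on boron secures where a pinacol ester of a β-substituted alkenyl boronate would not, and it needs the triflate to react in preference to the ring A chloride, which a ferrocenyl bis(diarylphosphine) palladium catalyst leaves untouched at 60 °C; KOTf removes the bromide ion that would otherwise block the cationic palladium.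

Step 6
Reactants: 13 N,N-di(propan-2-yl)carbamoyl chloride
Product: 15 ethenyl N,N-di(propan-2-yl)carbamate, via lithium ethenolate 14 (not isolated)
Conditions: n-BuLi, THF, rt, 16 h; then 13, DMPU, 0 °C → rt
Reagents that add atoms: tetrahydrofuran C1CCOC1
Why: α-Lithiation of THF and [3+2] cycloreversion give ethene and the lithium enolate of acetaldehyde, which is O-acylated by the carbamoyl chloride (enolate O-carbamoylation) to the vinyl carbamate reagent.

Step 7
Reactants: 12 (1R,2R)-boronic acid mac ester; 15 ethenyl N,N-di(propan-2-yl)carbamate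
Product: 19 (3R,4R)-4-(2-chloro-4,6-dimethoxyphenyl)-3-(3,5-dimethoxyphenyl)-4-(4-methoxyphenyl)but-1-en-2-yl N,N-di(propan-2-yl)carbamate, via lithiated carbamate 16 (not isolated), via lithium boronate complex 17 (not isolated), via iodoalkyl boronate 18 (not isolated)
Conditions: 15, s-BuLi, TMEDA, THF, −78 °C; 12, −78 °C; I2, THF/MeOH, −78 °C; NaOMe, → rt
Reagents that add atoms: none
Why: Zweifel-type olefination of a boronic ester with an α-lithiated enol carbamate, in which 16 adds to boron, iodine activates the alkene of complex 17 so that the benzylic carbon migrates from boron to carbon with retention of configuration to give 18, and methoxide-promoted anti elimination of boron and iodide gives the 1,1-disubstituted enol carbamate.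

Step 8
Reactants: 19 (3R,4R)-enol carbamate
Product: 20 1-chloro-2-[(1R,2S)-2-(3,5-dimethoxyphenyl)-1-(4-methoxyphenyl)but-3-yn-1-yl]-3,5-dimethoxybenzene
Conditions: LDA (2.2 equiv), THF, −78 °C; aq. NH4Cl at −78 °C
Reagents that add atoms: none
Why: Carbamate-directed β-vinylic lithiation and 1,2-elimination of lithium carbamate (the second stage of the stereospecific boronic ester alkynylation) give the terminal alkyne, which the second equivalent of base at once converts into its acetylide and so shields the propargylic stereocentre until the cold quench.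

Step 9
Reactants: 21 5-bromo-2-hydroxybenzonitrile; 22 4-methoxybenzyl chloride
Product: 23 5-bromo-2-[(4-methoxyphenyl)methoxy]benzonitrile
Conditions: K2CO3, DMF, 60 °C
Reagents that add atoms: none
Why: Williamson ether synthesis of an acidic ortho-cyanophenol with a reactive benzylic chloride.

Step 10
Reactants: 23 5-bromo-2-[(4-methoxyphenyl)methoxy]benzonitrile; 8 1-bromo-3,5-dimethoxybenzene
Product: 26 {5-bromo-2-[(4-methoxyphenyl)methoxy]phenyl}(3,5-dimethoxyphenyl)methanone, via aryl Grignard reagent 24 (not isolated), via magnesium ketimide 25 (not isolated)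
Conditions: 8, Mg, THF, reflux; 23, THF, reflux; 2 M aq. HCl, rt
Reagents that add atoms: water O
Why: Grignard addition to a nitrile stops at the N-magnesio ketimine and mild acid hydrolysis gives the benzophenone, the aryl bromide of 23 being inert to an aryl Grignard reagent and the 4-methoxybenzyl ether stable to dilute acid at room temperature.

Step 11
Reactants: 26 the benzophenone
Product: 27 hydrazone of 26
Conditions: N2H4·H2O (excess), AcOH (cat.), EtOH, reflux
Reagents that add atoms: hydrazine NN
Why: Hydrazone formation by condensation of the diaryl ketone with excess hydrazine, the E/Z mixture being of no consequence because both isomers give the same diazo compound.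

Step 12
Reactants: 27 hydrazone
Product: 29 (2R,3S)-5-bromo-3-(3,5-dimethoxyphenyl)-2-(4-methoxyphenyl)-2,3-dihydro-1-benzofuran (cis), via diaryldiazomethane 28 (not isolated)
Conditions: MnO2, MgSO4, CH2Cl2, 0 °C; filter; Rh2(S-PTAD)4 (1 mol %), CH2Cl2, 0 °C → rt
Reagents that add atoms: none
Why: Oxidation of the hydrazone to the diaryldiazomethane and dirhodium-catalysed intramolecular C–H insertion of the donor/donor carbene into the 4-methoxybenzylic C–H bond (1,5-insertion) close the dihydrofuran ring, the chiral carboxylate catalyst setting C3 and the concerted insertion delivering the cis-2,3-diaryl isomer.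

Step 13
Reactants: 29 cis-dihydrobenzofuran
Product: 30 (2S,3S)-5-bromo-3-(3,5-dimethoxyphenyl)-2-(4-methoxyphenyl)-2,3-dihydro-1-benzofuran (trans)
Conditions: BF3·OEt2, CH2Cl2, −20 → 0 °C
Reagents that add atoms: none
Why: Lewis-acid-mediated reversible ionisation of the C2–O bond to the 4-methoxybenzylic cation and reclosure (thermodynamic epimerisation) should give the more stable trans isomer by inverting C2 only, C3 not being involved.

Step 14
Reactants: 30 trans-bromide
Product: 31 2-[(2S,3S)-3-(3,5-dimethoxyphenyl)-2-(4-methoxyphenyl)-2,3-dihydro-1-benzofuran-5-yl]-4,4,5,5-tetramethyl-1,3,2-dioxaborolane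
Conditions: B2pin2, Pd(dppf)Cl2 (cat.), KOAc, dioxane, 90 °C
Reagents that add atoms: bis(pinacolato)diboron CC1(C)OB(OC1(C)C)B1OC(C)(C)C(C)(C)O1
Why: Miyaura borylation of the aryl bromide under neutral acetate conditions that do not disturb the benzylic ether or either stereocentre.

Step 15
Reactants: 20 chloro-alkyne; 31 dihydrobenzofuran boronate
Product: 32 octamethyl ether of the target
Conditions: Pd(OAc)2 (cat.), SPhos, K3PO4, toluene/H2O, 90 °C
Reagents that add atoms: none
Why: Domino carbopalladation–Suzuki–Miyaura coupling, in which oxidative addition of the ring A C–Cl bond to zerovalent palladium, syn 5-exo-dig insertion of the tethered terminal alkyne (closing the indane five-membered ring) and transmetalation of the alkenyl–palladium with boronate 31 followed by reductive elimination with retention place the dihydrobenzofuranyl group cis to ring A, i.e. the (Z)-alkene, with C1 and C2 as spectators.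

Step 16
Reactants: 32 octamethyl ether
Product: 33 CNP0184753.4 (target)
Conditions: BBr3 (excess), CH2Cl2, −78 → 0 °C; then H2O
Reagents that add atoms: none
Why: Lewis-acid ether cleavage (BBr3 demethylation) of the eight aryl methyl ethers at low temperature, the usual end-game for permethylated resveratrol oligomers, in which the trans-dihydrobenzofuran is the thermodynamic isomer so that reversible C2–O ionisation does not change it.

**Compound list**
1 | 1-chloro-3,5-dimethoxybenzene | COc1cc(Cl)cc(OC)c1 | starting material
2 | 2-chloro-4,6-dimethoxybenzaldehyde | COc1cc(OC)c(C=O)c(Cl)c1 | intermediate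
3 | 1-chloro-2-ethynyl-3,5-dimethoxybenzene | COc1cc(OC)c(C#C)c(Cl)c1 | intermediate
4 | acenaphthoquinone (acenaphthylene-1,2-dione) | O=C1C(=O)c2cccc3cccc1c23 | starting material
5 | cis-1,2-dimethyl-1,2-dihydroacenaphthylene-1,2-diol (meso, mac diol) | C[C@@]1(O)c2cccc3cccc(c23)[C@]1(C)O | intermediate
6 | 2-[(Z)-2-(2-chloro-4,6-dimethoxyphenyl)ethenyl]-1,3,2-benzodioxaborole (formed in the flask) | COc1cc(OC)c(/C=C\B2Oc3ccccc3O2)c(Cl)c1 | intermediate
7 | (Z)-2-(2-chloro-4,6-dimethoxyphenyl)ethenylboronic acid mac ester | COc1cc(OC)c(/C=C\B2O[C@]3(C)c4cccc5cccc(c45)[C@]3(C)O2)c(Cl)c1 | intermediate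
8 | 1-bromo-3,5-dimethoxybenzene | COc1cc(Br)cc(OC)c1 | starting material
9 | 4-methoxyphenyl trifluoromethanesulfonate | COc1ccc(OS(=O)(=O)C(F)(F)F)cc1 | starting material
10 | 3,5-dimethoxyphenyllithium (formed in the flask) | [Li]c1cc(OC)cc(OC)c1 | intermediate
11 | lithium [(Z)-2-(2-chloro-4,6-dimethoxyphenyl)ethenyl](3,5-dimethoxyphenyl)borate of diol 5 (formed in the flask; either orientation at boron) | [Li+].COc1cc(OC)c(/C=C\[B-]2(c3cc(OC)cc(OC)c3)O[C@]3(C)c4cccc5cccc(c45)[C@]3(C)O2)c(Cl)c1 | intermediate
12 | (1R,2R)-2-(2-chloro-4,6-dimethoxyphenyl)-1-(3,5-dimethoxyphenyl)-2-(4-methoxyphenyl)ethylboronic acid mac ester | COc1ccc([C@@H]([C@@H](B2O[C@]3(C)c4cccc5cccc(c45)[C@]3(C)O2)c2cc(OC)cc(OC)c2)c2c(OC)cc(OC)cc2Cl)cc1 | intermediate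
13 | N,N-di(propan-2-yl)carbamoyl chloride | CC(C)N(C(C)C)C(Cl)=O | starting material
14 | lithium ethenolate (formed in the flask) | [Li+].[O-]C=C | intermediate
15 | ethenyl N,N-di(propan-2-yl)carbamate | C=COC(=O)N(C(C)C)C(C)C | intermediate
16 | 1-lithioethenyl N,N-di(propan-2-yl)carbamate (formed in the flask) | [Li]C(=C)OC(=O)N(C(C)C)C(C)C | intermediate
17 | lithium borate from 12 and 16 (formed in the flask) | [Li+].COc1ccc([C@@H]([C@@H]([B-]2(C(=C)OC(=O)N(C(C)C)C(C)C)O[C@]3(C)c4cccc5cccc(c45)[C@]3(C)O2)c2cc(OC)cc(OC)c2)c2c(OC)cc(OC)cc2Cl)cc1 | intermediate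
18 | β-iodoalkyl mac boronate after the 1,2-shift (formed in the flask; configuration at the new quaternary carbon not specified, it is lost in the elimination) | COc1ccc([C@@H]([C@@H](C(CI)(OC(=O)N(C(C)C)C(C)C)B2O[C@]3(C)c4cccc5cccc(c45)[C@]3(C)O2)c2cc(OC)cc(OC)c2)c2c(OC)cc(OC)cc2Cl)cc1 | intermediate
19 | (3R,4R)-4-(2-chloro-4,6-dimethoxyphenyl)-3-(3,5-dimethoxyphenyl)-4-(4-methoxyphenyl)but-1-en-2-yl N,N-di(propan-2-yl)carbamate | COc1ccc([C@@H]([C@@H](C(=C)OC(=O)N(C(C)C)C(C)C)c2cc(OC)cc(OC)c2)c2c(OC)cc(OC)cc2Cl)cc1 | intermediate
20 | 1-chloro-2-[(1R,2S)-2-(3,5-dimethoxyphenyl)-1-(4-methoxyphenyl)but-3-yn-1-yl]-3,5-dimethoxybenzene | COc1ccc([C@@H]([C@@H](C#C)c2cc(OC)cc(OC)c2)c2c(OC)cc(OC)cc2Cl)cc1 | intermediate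
21 | 5-bromo-2-hydroxybenzonitrile | N#Cc1cc(Br)ccc1O | starting material
22 | 4-methoxybenzyl chloride | COc1ccc(CCl)cc1 | starting material
23 | 5-bromo-2-[(4-methoxyphenyl)methoxy]benzonitrile | COc1ccc(COc2ccc(Br)cc2C#N)cc1 | intermediate
24 | 3,5-dimethoxyphenylmagnesium bromide (formed in the flask) | COc1cc(OC)cc([Mg]Br)c1 | intermediate
25 | N-bromomagnesio ketimine from 23 and 24 (formed in the flask) | COc1ccc(COc2ccc(Br)cc2C(=N[Mg]Br)c2cc(OC)cc(OC)c2)cc1 | intermediate
26 | {5-bromo-2-[(4-methoxyphenyl)methoxy]phenyl}(3,5-dimethoxyphenyl)methanone | COc1ccc(COc2ccc(Br)cc2C(=O)c2cc(OC)cc(OC)c2)cc1 | intermediate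
27 | hydrazone of 26 (E/Z mixture) | COc1ccc(COc2ccc(Br)cc2C(=NN)c2cc(OC)cc(OC)c2)cc1 | intermediate
28 | {5-bromo-2-[(4-methoxyphenyl)methoxy]phenyl}(3,5-dimethoxyphenyl)diazomethane (formed in the flask) | COc1ccc(COc2ccc(Br)cc2C(=[N+]=[N-])c2cc(OC)cc(OC)c2)cc1 | intermediate
29 | (2R,3S)-5-bromo-3-(3,5-dimethoxyphenyl)-2-(4-methoxyphenyl)-2,3-dihydro-1-benzofuran (cis) | Brc1ccc2c(c1)[C@H](c1cc(OC)cc(OC)c1)[C@H](c1ccc(OC)cc1)O2 | intermediate
30 | (2S,3S)-5-bromo-3-(3,5-dimethoxyphenyl)-2-(4-methoxyphenyl)-2,3-dihydro-1-benzofuran (trans) | Brc1ccc2c(c1)[C@H](c1cc(OC)cc(OC)c1)[C@@H](c1ccc(OC)cc1)O2 | intermediate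
31 | 2-[(2S,3S)-3-(3,5-dimethoxyphenyl)-2-(4-methoxyphenyl)-2,3-dihydro-1-benzofuran-5-yl]-4,4,5,5-tetramethyl-1,3,2-dioxaborolane | CC1(C)OB(OC1(C)C)c1ccc2c(c1)[C@H](c1cc(OC)cc(OC)c1)[C@@H](c1ccc(OC)cc1)O2 | intermediate
32 | octamethyl ether of the target: (2S,3S)-5-{(Z)-[(2R,3R)-2-(3,5-dimethoxyphenyl)-4,6-dimethoxy-3-(4-methoxyphenyl)-2,3-dihydro-1H-inden-1-ylidene]methyl}-3-(3,5-dimethoxyphenyl)-2-(4-methoxyphenyl)-2,3-dihydro-1-benzofuran | COc1ccc([C@@H]2c3c(OC)cc(OC)cc3/C(=C\c3ccc4c(c3)[C@H](c3cc(OC)cc(OC)c3)[C@@H](c3ccc(OC)cc3)O4)[C@H]2c2cc(OC)cc(OC)c2)cc1 | intermediate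
33 | CNP0184753.4 (indane C1 R, C2 R; exocyclic alkene Z; dihydrobenzofuran C2 S, C3 S) | Oc1ccc([C@@H]2c3c(O)cc(O)cc3/C(=C\c3ccc4c(c3)[C@H](c3cc(O)cc(O)c3)[C@@H](c3ccc(O)cc3)O4)[C@H]2c2cc(O)cc(O)c2)cc1 | target

**Step count and risks**
Total steps: 16. Longest linear sequence: 8 steps (1, 2, 4, 5, 7, 8, 15, 16); the fragment branch (9 to 14, then 15 and 16) is equally long.

Most likely to fail, riskiest first:

Step 5. The cationic aryl–palladium may fail to coordinate the alkene next to the 2,6-disubstituted ring, so that direct transfer of the alkenyl group from boron to palladium (plain Suzuki–Miyaura coupling) or breakdown of the boronate complex takes over; poor facial selectivity is the second danger. The fallback exchanges the roles of the two C1 aryl groups, so that the alkene is an unhindered (E)-styrenyl boronate and the crowded ring arrives on palladium. It sets out from aldehyde 2, diol 5 and bromide 8 and returns at 12. Aldehyde 2 is oxidised with mCPBA (Dakin-type Baeyer–Villiger reaction) to 2-chloro-4,6-dimethoxyphenyl formate F1, which is methanolysed (K2CO3, MeOH) to 2-chloro-4,6-dimethoxyphenol F2 and converted (Tf2O, pyridine) into 2-chloro-4,6-dimethoxyphenyl trifluoromethanesulfonate F3. Commercial (E)-2-(4-methoxyphenyl)ethenylboronic acid is esterified with 5 (MgSO4, CH2Cl2) to (E)-2-(4-methoxyphenyl)ethenylboronic acid mac ester F4. Aryllithium 10 (from 8) adds to F4 to give the lithium boronate complex F5, which is coupled with F3 under the catalyst system of step 5, the ligand enantiomer again being fixed by a first run. Anti addition across the (E)-alkene, with ring A now delivered to the carbon that already bears the anisyl group, gives the same (1R,2R) compound 12.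

Step 15. Intermolecular reactions of the free terminal alkyne (palladium acetylide formation, oligomerisation) or direct biaryl coupling at the aryl–palladium stage may outrun the ring-closing insertion, and the alkenyl–palladium may lose its geometry before transmetalation. The fallback forms the aryl–alkene bond first and closes the ring by a Heck reaction. It sets out from alkyne 20 and bromide 30 (step 14 is then not needed) and returns at 32. Sonogashira coupling (Pd(PPh3)2Cl2, copper iodide CuI, Et3N, THF, 50 °C; the ring A chloride is inert to this catalyst) gives the diarylalkyne F6. Lindlar semihydrogenation (Pd on CaCO3 poisoned with Pb(OAc)2, quinoline, H2, EtOAc) gives the (Z)-alkene F7. Intramolecular Heck reaction (Pd2(dba)3, P(t-Bu)3, Cy2NMe, dioxane, 100 °C) closes the indane ring by 5-exo-trig syn insertion. Syn β-hydride elimination of the only available β-hydrogen, the one on C3, then transfers the (Z) geometry of F7 into the exocyclic alkene with the dihydrobenzofuranyl group cis to ring A, which is 32.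

Step 8. LDA may deprotonate elsewhere: at the ring A C–H between chlorine and methoxy (aryne formation on warming) or at the doubly activated methine next to the enol carbamate (epimerisation of C2 or allene formation). The fallback builds the alkyne by carbonyl homologation and replaces steps 7 and 8 together. It sets out from boronic ester 12 and returns at alkyne 20. Matteson homologation (BrCH2Cl, n-BuLi, THF, −78 °C → rt) proceeds through the chloromethyl boronate complex F8 and gives the one-carbon-homologated mac boronate F9 with retention at the migrating carbon. Oxidation (NaOH, H2O2) gives the primary alcohol F10, and Dess–Martin periodinane gives the aldehyde F11. A Corey–Fuchs sequence follows: CBr4/PPh3 (Et3N, CH2Cl2, 0 °C) gives the dibromoalkene F12, and n-BuLi (THF, −78 °C), whose bromine–lithium exchange is far faster than any arene deprotonation, gives 20 after a cold quench.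

**Further compounds**
F1 | step 5 | 2-chloro-4,6-dimethoxyphenyl formate | COc1cc(OC)c(OC=O)c(Cl)c1
F2 | step 5 | 2-chloro-4,6-dimethoxyphenol | COc1cc(OC)c(O)c(Cl)c1
F3 | step 5 | 2-chloro-4,6-dimethoxyphenyl trifluoromethanesulfonate | COc1cc(OC)c(OS(=O)(=O)C(F)(F)F)c(Cl)c1
F4 | step 5 | (E)-2-(4-methoxyphenyl)ethenylboronic acid mac ester | COc1ccc(/C=C/B2O[C@]3(C)c4cccc5cccc(c45)[C@]3(C)O2)cc1
F5 | step 5 | lithium [(E)-2-(4-methoxyphenyl)ethenyl](3,5-dimethoxyphenyl)borate of diol 5 | [Li+].COc1ccc(/C=C/[B-]2(c3cc(OC)cc(OC)c3)O[C@]3(C)c4cccc5cccc(c45)[C@]3(C)O2)cc1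
F6 | step 15 | diarylalkyne from 20 and 30 (configurations as in 20 and 30) | COc1ccc([C@@H]([C@@H](C#Cc2ccc3c(c2)[C@H](c2cc(OC)cc(OC)c2)[C@@H](c2ccc(OC)cc2)O3)c2cc(OC)cc(OC)c2)c2c(OC)cc(OC)cc2Cl)cc1
F7 | step 15 | (Z)-alkene from semihydrogenation of F6 | COc1ccc([C@@H]([C@@H](/C=C\c2ccc3c(c2)[C@H](c2cc(OC)cc(OC)c2)[C@@H](c2ccc(OC)cc2)O3)c2cc(OC)cc(OC)c2)c2c(OC)cc(OC)cc2Cl)cc1
F8 | step 8 | lithium (chloromethyl)borate from 12 | [Li+].COc1ccc([C@@H]([C@@H]([B-]2(CCl)O[C@]3(C)c4cccc5cccc(c45)[C@]3(C)O2)c2cc(OC)cc(OC)c2)c2c(OC)cc(OC)cc2Cl)cc1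
F9 | step 8 | one-carbon-homologated mac boronate | COc1ccc([C@@H]([C@@H](CB2O[C@]3(C)c4cccc5cccc(c45)[C@]3(C)O2)c2cc(OC)cc(OC)c2)c2c(OC)cc(OC)cc2Cl)cc1
F10 | step 8 | primary alcohol from oxidation of F9 | COc1ccc([C@@H]([C@@H](CO)c2cc(OC)cc(OC)c2)c2c(OC)cc(OC)cc2Cl)cc1
F11 | step 8 | aldehyde from F10 | COc1ccc([C@@H]([C@@H](C=O)c2cc(OC)cc(OC)c2)c2c(OC)cc(OC)cc2Cl)cc1
F12 | step 8 | 1,1-dibromoalkene from F11 | COc1ccc([C@@H]([C@@H](C=C(Br)Br)c2cc(OC)cc(OC)c2)c2c(OC)cc(OC)cc2Cl)cc1
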